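## Retrosynthetic overview
1. Numbering (daucane): C1 ring-fusion C(CH3), C2/C3 CH2, C4 C(OH)(iPr), C5 ring-fusion CH, C6 CH–O-acyl, C7 CH2, C8 spiro-epoxide carbon (C14 is its CH2), C9/C10 diol carbons. β is the face carrying the C1 methyl group.
2. Endgame: the oxirane comes from the C8/C14 diol. C6–O and C5–H come from a C5=C6 alkene by hydrosilylation tethered to O8. O8 and O9 come from a C8=C9 alkene by osmylation steered by the 10α-OH.
3. Key disconnection: the resulting cyclohepta-1,4-diene is cut at C7–C8 and C1–C10. This is a formal (4+3) of 1-vinylcyclopentene 6 (C7=C6–C5=C1) with the vinylcarbenoid from 10 (C8, C9=C10), run as cyclopropanation (C7–C8, C6–C8) followed by a Cope shift.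
4. Enabling feature: C7, the only CH2 of the seven-membered ring, separates C6 and C8, so O6, O8, O9 and H5 can all descend from a skipped C5=C6/C8=C9 diene. C8 carries the one-carbon branch C14 (the ester of a diazoacetate). The opposite C1–C10 bond joins the quaternary carbon shared with the five-membered ring to a carbinol carbon, and these two carbons are the ends of a divinylcyclopropane.
5. Ring order: cyclopentane (cleavage of the cyclohexene of (S)-terpinen-4-ol and aldol re-closure, C4 kept) → transient cyclopropane → cycloheptane → temporary oxasilolane → oxirane.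

Key step: step 7

Assumption 1: the sense of induction of the dirhodium prolinate is taken from the accepted model ((S)-catalyst gives (1R,2S)-type cyclopropanes). This calls for Rh2(S-DOSP)4 here, and its antipode is equally commercial should the sense prove opposite.
Assumption 2: commercial (+)-terpinen-4-ol may not be enantiopure. Under catalyst control in step 7 its minor enantiomer should end up mainly in a diastereomer of 12 that chromatography removes.

## Route

Step 1
Reactants: 1 (S)-(+)-terpinen-4-ol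
Product: 2 (S)-terpinen-4-ol triethylsilyl ether
Conditions: TESOTf, 2,6-lutidine, CH2Cl2, 0 °C
Reagents that add atoms: triethylsilyl triflate, CC[Si](CC)(CC)OS(=O)(=O)C(F)(F)F
Why: O-silylation with a silyl triflate reaches this hindered tertiary alcohol and masks it against retro-aldol cleavage (steps 2–3) and O–H insertion (step 7), leaving the C4 stereocentre untouched.

Step 2
Reactants: 2 (S)-terpinen-4-ol triethylsilyl ether
Product: 4 (S)-3-isopropyl-6-oxo-3-(triethylsilyloxy)heptanal, via secondary ozonide 3 (not isolated)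
Conditions: O3, CH2Cl2, −78 °C; then Me2S, −78 °C → rt
Reagents that add atoms: ozone, [O-][O+]=O
Why: Ozonolysis with reductive work-up cleaves the only C=C bond and opens the six-membered ring, while C4 lies off the reacting carbons and keeps its configuration.

Step 3
Reactants: 4 (S)-3-isopropyl-6-oxo-3-(triethylsilyloxy)heptanal
Product: 5 (R)-5-isopropyl-2-methyl-5-(triethylsilyloxy)cyclopent-1-ene-1-carbaldehyde
Conditions: piperidine (cat.), AcOH (cat.), toluene, 80 °C, Dean–Stark
Reagents that add atoms: none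
Why: Intramolecular aldol condensation through the enamine of the aldehyde (5-exo-trig attack of C5 on the methyl ketone C1, then loss of water) re-closes the chain as the cyclopentene, the amine/acid couple favouring aldehyde-enamine over ketone-enolate closure.

Step 4
Reactants: 5 (R)-5-isopropyl-2-methyl-5-(triethylsilyloxy)cyclopent-1-ene-1-carbaldehyde
Product: 6 (R)-5-isopropyl-2-methyl-5-(triethylsilyloxy)-1-vinylcyclopent-1-ene
Conditions: Ph3PCH3Br, KOtBu, THF, 0 °C → rt
Reagents that add atoms: methyltriphenylphosphonium bromide, C[P+](c1ccccc1)(c1ccccc1)c1ccccc1.[Br-]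
Why: Wittig methylenation of the enal installs C7 and completes the C7=C6–C5=C1 diene without touching C4.

Step 5
Reactants: 7 ethyl diazoacetate; 8 2-oxoethyl benzoate
Product: 9 ethyl 4-(benzoyloxy)-2-diazo-3-hydroxybutanoate (racemic)
Conditions: DBU (15 mol %), MeCN, 0 °C → rt
Reagents that add atoms: none
Why: Base-catalysed aldol-type addition of the diazoacetate carbon to the aldehyde joins C8 to C9, and the racemic carbinol centre is erased in step 6.

Step 6
Reactants: 9 ethyl 4-(benzoyloxy)-2-diazo-3-hydroxybutanoate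
Product: 10 ethyl (E)-4-(benzoyloxy)-2-diazobut-3-enoate
Conditions: POCl3, Et3N, CH2Cl2, 0 °C → rt; used fresh
Reagents that add atoms: none
Why: Dehydration of a β-hydroxy-α-diazo ester through its dichlorophosphate is the standard entry to vinyldiazoacetates, and elimination from the least crowded rotamer should give the E enol benzoate.

Step 7
Reactants: 6 (R)-5-isopropyl-2-methyl-5-(triethylsilyloxy)-1-vinylcyclopent-1-ene; 10 ethyl (E)-4-(benzoyloxy)-2-diazobut-3-enoate
Product: 12 ethyl 10α-benzoyloxy-4β-(triethylsilyloxy)dauca-5,8-dien-14-oate (1β-methyl), via cis-divinylcyclopropane 11 (not isolated)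
Conditions: Rh2(S-DOSP)4 (1 mol %), hexanes/PhCF3, slow addition of 10 (1.5 equiv), −20 °C → rt; then 60 °C
Reagents that add atoms: none
Why: Loss of N2 from 10 on the rhodium catalyst gives a donor/acceptor vinylcarbenoid whose carbene carbon C8 adds to the terminal vinyl group of 6 in a concerted asynchronous [2+1] step, making C7–C8 and C6–C8 and closing the three-membered ring of 11 with the enol-benzoate arm cis to the cyclopentenyl group; 11 then undergoes a [3,3] Cope shift through the endo boat that breaks C6–C8 and joins C10 to C1, so C7–C8 and C1–C10 remain as the two new bonds of the seven-membered ring. The closest known reaction type is the tandem cyclopropanation/Cope rearrangement (formal (4+3) cycloaddition) of vinyldiazoacetates with 1,3-dienes, including 1-vinylcycloalkenes whose fully substituted alkene carbon becomes a methyl-bearing quaternary centre. Modes of closure: the cyclopropane by [2+1] carbene addition, the cycloheptadiene by six-electron sigmatropic ring expansion (3 → 7) of the cis-divinylcyclopropane. Stereocentres: the chiral catalyst selects the face of the vinyl group and so fixes C6/C8 of 11, the single reactive endo-boat rotamer relays this to C1 (C10 bonds on the α face, CH3 ends β), and the E enol ester together with the ring-locked alkene geometry (CH3 cis to C6) places O10 trans to the methyl group (10α), with C4 a spectator. Selectivity needed: the monosubstituted C6=C7 bond must react in preference to the tetrasubstituted C5=C1 bond and the allylic C–H bonds (secured by sterics), the carbene carbon in preference to the vinylogous C10 (secured by the E substituent, the weakly donating benzoate and the non-polar medium), and catalyst control must override substrate control of the face (the reacting CH2 terminus lies far from C4). The step thereby delivers the seven-membered ring, the quaternary C1, the C10 carbinol, the C14 carbon and both alkene handles from two small fragments.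

Step 8
Reactants: 12 ethyl 10α-benzoyloxy-4β-(triethylsilyloxy)dauca-5,8-dien-14-oate
Product: 13 4β-(triethylsilyloxy)dauca-5,8-diene-10α,14-diol
Conditions: DIBAL-H (6 equiv), CH2Cl2, −78 → −20 °C; Rochelle salt
Reagents that add atoms: none
Why: DIBAL-H reduction turns the conjugated ester into the allylic alcohol C14–OH and cleaves the benzoate at its acyl carbon, so the C10–O bond and its configuration are kept.

Step 9
Reactants: 13 4β-(triethylsilyloxy)dauca-5,8-diene-10α,14-diol
Product: 15 4β-(triethylsilyloxy)dauc-5-ene-8α,9α,10α,14-tetraol, via osmate(VI) ester 14 (not isolated)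
Conditions: OsO4 (1.05 equiv), TMEDA (1.1 equiv), CH2Cl2, −78 °C; then aq Na2SO3, THF, 60 °C
Reagents that add atoms: osmium tetroxide, O=[Os](=O)(=O)=O
Why: In this hydrogen-bond-directed syn-dihydroxylation the OsO4·TMEDA complex is held by the 10α-OH and adds to the α face of C8=C9, setting C8 and C9, while C5=C6, flanked by two quaternary carbons and lacking a free OH, should stay inert.

Step 10
Reactants: 15 4β-(triethylsilyloxy)dauc-5-ene-8α,9α,10α,14-tetraol
Product: 16 9α,10α,14-tris(tert-butyldimethylsilyloxy)-4β-(triethylsilyloxy)dauc-5-en-8α-ol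
Conditions: TBSOTf (3.3 equiv), 2,6-lutidine, CH2Cl2, −78 → 0 °C
Reagents that add atoms: tert-butyldimethylsilyl triflate, CC(C)(C)[Si](C)(C)OS(=O)(=O)C(F)(F)F
Why: Rate-graded silylation (primary > secondary >> tertiary) covers O14, O9 and O10 and leaves the crowded tertiary 8α-OH free as the tether point.

Step 11
Reactants: 16 9α,10α,14-tris(tert-butyldimethylsilyloxy)-4β-(triethylsilyloxy)dauc-5-en-8α-ol
Product: 18 6α,8α-(dimethylsilanediyloxy)-bridged daucane (oxasilolane C6–SiMe2–O8; 5α-H), via dimethylsilyl ether 17 (not isolated)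
Conditions: Me2SiHCl, Et3N, DMAP (cat.), CH2Cl2, 0 °C; filtration; then Pt2(dvtms)3 (1 mol % Pt), toluene, 60 °C
Reagents that add atoms: chlorodimethylsilane, C[SiH](C)Cl
Why: In this intramolecular Pt(0)-catalysed hydrosilylation of a homoallylic alcohol (5-exo) the O8 tether can reach C6 only from the α face, and syn addition of Si–H places Si on C6 (α) and H on C5 (α), which fixes the trans ring fusion.

Step 12
Reactants: 18 oxasilolane
Product: 19 9α,10α,14-tris(tert-butyldimethylsilyloxy)-4β-(triethylsilyloxy)daucane-6α,8α-diol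
Conditions: 30% H2O2, KF, KHCO3, THF/MeOH, rt
Reagents that add atoms: hydrogen peroxide, OO
Why: Tamao–Fleming oxidation replaces the C6–Si bond by C6–OH with retention and releases O8, giving the 6α-alcohol.

Step 13
Reactants: 19 9α,10α,14-tris(tert-butyldimethylsilyloxy)-4β-(triethylsilyloxy)daucane-6α,8α-diol
Product: 20 6α-isovalerate of 19
Conditions: isovaleric anhydride, DMAP, Et3N, CH2Cl2, rt
Reagents that add atoms: isovaleric anhydride, CC(C)CC(=O)OC(=O)CC(C)C
Why: DMAP-catalysed acylation takes the only secondary hydroxyl, since the tertiary 8α-OH does not compete.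

Step 14
Reactants: 20 6α-isovalerate
Product: 21 6α-(isovaleroyloxy)daucane-4β,8α,9α,10α,14-pentaol
Conditions: HF·pyridine, pyridine/THF, 0 °C → rt
Reagents that add atoms: none
Why: Fluoride-driven desilylation under mildly acidic conditions removes all four silyl groups before the acid-sensitive oxirane exists and without moving the ester.

Step 15
Reactants: 21 6α-(isovaleroyloxy)daucane-4β,8α,9α,10α,14-pentaol
Product: 23 target CNP0307265.1 (8α,14-epoxy-6α-isovaleroyloxydaucane-4β,9α,10α-triol), via primary mesylate 22 (not isolated)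
Conditions: MsCl (1.05 equiv), 2,4,6-collidine, CH2Cl2, −20 °C; then DBU, rt
Reagents that add atoms: none
Why: Collidine-mediated mesylation selects the only primary hydroxyl, and DBU then closes the oxirane by 3-exo-tet intramolecular Williamson displacement from O8, so the C8–O bond is never broken and the epoxide oxygen stays α.

## Compound list
1 | (S)-(+)-terpinen-4-ol | CC1=CC[C@](O)(C(C)C)CC1 | starting material
2 | (S)-terpinen-4-ol triethylsilyl ether | CC1=CC[C@](O[Si](CC)(CC)CC)(C(C)C)CC1 | intermediate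
3 | secondary ozonide of 2 (mixture at the two acetal carbons) | CC12CC[C@@](O[Si](CC)(CC)CC)(C(C)C)CC(OO1)O2 | intermediate
4 | (S)-3-isopropyl-6-oxo-3-(triethylsilyloxy)heptanal | O=CC[C@](O[Si](CC)(CC)CC)(C(C)C)CCC(C)=O | intermediate
5 | (R)-5-isopropyl-2-methyl-5-(triethylsilyloxy)cyclopent-1-ene-1-carbaldehyde | O=CC1=C(C)CC[C@@]1(O[Si](CC)(CC)CC)C(C)C | intermediate
6 | (R)-5-isopropyl-2-methyl-5-(triethylsilyloxy)-1-vinylcyclopent-1-ene | C=CC1=C(C)CC[C@@]1(O[Si](CC)(CC)CC)C(C)C | intermediate
7 | ethyl diazoacetate | CCOC(=O)C=[N+]=[N-] | starting material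
8 | 2-oxoethyl benzoate | O=CCOC(=O)c1ccccc1 | starting material
9 | ethyl 4-(benzoyloxy)-2-diazo-3-hydroxybutanoate (racemic) | CCOC(=O)C(=[N+]=[N-])C(O)COC(=O)c1ccccc1 | intermediate
10 | ethyl (E)-4-(benzoyloxy)-2-diazobut-3-enoate | CCOC(=O)C(=[N+]=[N-])/C=C/OC(=O)c1ccccc1 | intermediate
11 | cis-divinylcyclopropane (alkenyl arms cis, ester trans to cyclopentenyl) | CCOC(=O)[C@]1(/C=C/OC(=O)c2ccccc2)C[C@H]1C3=C(C)CC[C@@]3(O[Si](CC)(CC)CC)C(C)C | intermediate
12 | ethyl 10α-benzoyloxy-4β-(triethylsilyloxy)dauca-5,8-dien-14-oate | C1C(C(=O)OCC)=C[C@@H](OC(=O)c3ccccc3)[C@@]2(C)CC[C@@](O[Si](CC)(CC)CC)(C(C)C)C2=C1 | intermediate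
13 | 4β-(triethylsilyloxy)dauca-5,8-diene-10α,14-diol | C1C(CO)=C[C@@H](O)[C@@]2(C)CC[C@@](O[Si](CC)(CC)CC)(C(C)C)C2=C1 | intermediate
14 | 8α,9α-osmate(VI) ester, TMEDA chelate | C1[C@](O5)(CO)[C@@H](O[Os-2]56(=O)(=O)[N+](C)(C)CC[N+]6(C)C)[C@@H](O)[C@@]2(C)CC[C@@](O[Si](CC)(CC)CC)(C(C)C)C2=C1 | intermediate
15 | 4β-(triethylsilyloxy)dauc-5-ene-8α,9α,10α,14-tetraol | C1[C@](O)(CO)[C@@H](O)[C@@H](O)[C@@]2(C)CC[C@@](O[Si](CC)(CC)CC)(C(C)C)C2=C1 | intermediate
16 | 9α,10α,14-tris(TBS) ether, 8α-OH free | C1[C@](O)(CO[Si](C)(C)C(C)(C)C)[C@@H](O[Si](C)(C)C(C)(C)C)[C@@H](O[Si](C)(C)C(C)(C)C)[C@@]2(C)CC[C@@](O[Si](CC)(CC)CC)(C(C)C)C2=C1 | intermediate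
17 | 8α-O-dimethylsilyl ether of 16 | C1[C@](O[SiH](C)C)(CO[Si](C)(C)C(C)(C)C)[C@@H](O[Si](C)(C)C(C)(C)C)[C@@H](O[Si](C)(C)C(C)(C)C)[C@@]2(C)CC[C@@](O[Si](CC)(CC)CC)(C(C)C)C2=C1 | intermediate
18 | oxasilolane (C6–SiMe2–O8 on the α face, 5α-H) | C[Si]3(C)[C@H]1C[C@](O3)(CO[Si](C)(C)C(C)(C)C)[C@@H](O[Si](C)(C)C(C)(C)C)[C@@H](O[Si](C)(C)C(C)(C)C)[C@@]2(C)CC[C@@](O[Si](CC)(CC)CC)(C(C)C)[C@H]12 | intermediate
19 | 6α,8α-diol | O[C@H]1C[C@](O)(CO[Si](C)(C)C(C)(C)C)[C@@H](O[Si](C)(C)C(C)(C)C)[C@@H](O[Si](C)(C)C(C)(C)C)[C@@]2(C)CC[C@@](O[Si](CC)(CC)CC)(C(C)C)[C@H]12 | intermediate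
20 | 6α-isovalerate | CC(C)CC(=O)O[C@H]1C[C@](O)(CO[Si](C)(C)C(C)(C)C)[C@@H](O[Si](C)(C)C(C)(C)C)[C@@H](O[Si](C)(C)C(C)(C)C)[C@@]2(C)CC[C@@](O[Si](CC)(CC)CC)(C(C)C)[C@H]12 | intermediate
21 | 6α-(isovaleroyloxy)daucane-4β,8α,9α,10α,14-pentaol | CC(C)CC(=O)O[C@H]1C[C@](O)(CO)[C@@H](O)[C@@H](O)[C@@]2(C)CC[C@@](O)(C(C)C)[C@H]12 | intermediate
22 | 14-mesylate of 21 | CC(C)CC(=O)O[C@H]1C[C@](O)(COS(C)(=O)=O)[C@@H](O)[C@@H](O)[C@@]2(C)CC[C@@](O)(C(C)C)[C@H]12 | intermediate
23 | CNP0307265.1 | CC(C)CC(=O)O[C@H]1C[C@]2(CO2)[C@@H](O)[C@@H](O)[C@@]2(C)CC[C@@](O)(C(C)C)[C@H]12 | target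

## Step count
Total step count: 15. Longest linear sequence: 13 (steps 1–4 and 7–15).

## Steps most likely to fail

**Step 7.**
- What may go wrong: the diene is captured at the vinylogous carbon of the acyloxy-substituted carbenoid, or 10 closes to a pyrazole before it meets the catalyst.
- Fallback (sets out from 6 and 7, returns at 15): the C10 oxygen is left out of the cycloaddition and introduced afterwards. DBU-catalysed addition of 7 to acetaldehyde gives ethyl 2-diazo-3-hydroxybutanoate F1, and POCl3/Et3N gives the parent ethyl 2-diazobut-3-enoate F2. With 6 and Rh2(S-DOSP)4 this should pass through the cis-divinylcyclopropane F3 to ethyl 4β-(triethylsilyloxy)dauca-5,8-dien-14-oate F4. DIBAL-H gives the allylic alcohol F5. Sharpless asymmetric epoxidation with L-(+)-diethyl tartrate (reagent control) gives the 8α,9α-epoxy alcohol F6. PhSeNa opens the oxirane at the secondary C9 to the 9β-phenylselanyl-8α,14-diol F7. H2O2 triggers selenoxide syn-elimination towards C10 to give the 9-ene-8α,14-diol F8. OsO4·TMEDA, now guided by the tertiary 8α-OH and reinforced by the β-methyl group next to C10, adds to the α face of C9=C10 and gives 15.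

**Step 11.**
- What may go wrong: slow insertion of the hindered trisubstituted alkene into Pt–H, leading to alkene migration or loss of the Si–H group.
- Fallback (sets out from 16, returns at 19): the C6 oxygen is brought in without facial control and both centres are then corrected. BH3·THF followed by NaOH/H2O2 should add from the open β face to give the cis-fused 5β-H,6β-alcohol F9. Dess–Martin oxidation gives the cis-fused 6-ketone F10. DBU equilibrates C5 to the trans-fused 6-ketone F11, in which C6 lies anti to the isopropyl group. Narasaka–Prasad reduction (Et2BOMe, NaBH4), through the boron chelate with the 8α-OH, gives the syn-1,3-diol 19.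

**Step 9.**
- What may go wrong: poor facial selectivity, if the 10α-OH sits near the alkene plane and hydrogen bonding cannot hold the reagent on the α face.
- Fallback (sets out from 13, returns at 15): hydrogen-bond direction is replaced by covalent vanadate delivery plus a reductive transposition. VO(acac)2/TBHP gives the 8α,9α-epoxy-10α,14-diol F12. Appel iodination (I2, PPh3, imidazole) of the primary alcohol gives the epoxy iodide F13. Zn/EtOH opens it reductively to the 8(14)-methylene-9α,10α-diol F14, retaining the C9–O bond. A second VO(acac)2/TBHP epoxidation, delivered from O9, gives the 8α,14-spiro-epoxide F15. KOH in aqueous DMSO opens this at the primary C14 to give 15.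

## Further compounds
F1 | step 7 | ethyl 2-diazo-3-hydroxybutanoate (racemic) | CCOC(=O)C(=[N+]=[N-])C(C)O
F2 | step 7 | ethyl 2-diazobut-3-enoate | CCOC(=O)C(=[N+]=[N-])C=C
F3 | step 7 | cis-divinylcyclopropane without the benzoate | CCOC(=O)[C@]1(C=C)C[C@H]1C2=C(C)CC[C@@]2(O[Si](CC)(CC)CC)C(C)C
F4 | step 7 | ethyl 4β-(triethylsilyloxy)dauca-5,8-dien-14-oate | C1C(C(=O)OCC)=CC[C@@]2(C)CC[C@@](O[Si](CC)(CC)CC)(C(C)C)C2=C1
F5 | step 7 | 4β-(triethylsilyloxy)dauca-5,8-dien-14-ol | C1C(CO)=CC[C@@]2(C)CC[C@@](O[Si](CC)(CC)CC)(C(C)C)C2=C1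
F6 | step 7 | 8α,9α-epoxy-4β-(triethylsilyloxy)dauc-5-en-14-ol | C1[C@@]3(CO)O[C@H]3C[C@@]2(C)CC[C@@](O[Si](CC)(CC)CC)(C(C)C)C2=C1
F7 | step 7 | 9β-phenylselanyl-4β-(triethylsilyloxy)dauc-5-ene-8α,14-diol | C1[C@](O)(CO)[C@H]([Se]c3ccccc3)C[C@@]2(C)CC[C@@](O[Si](CC)(CC)CC)(C(C)C)C2=C1
F8 | step 7 | 4β-(triethylsilyloxy)dauca-5,9-diene-8α,14-diol | C1[C@](O)(CO)C=C[C@@]2(C)CC[C@@](O[Si](CC)(CC)CC)(C(C)C)C2=C1
F9 | step 11 | cis-fused 5β-H,6β-alcohol | O[C@@H]1C[C@](O)(CO[Si](C)(C)C(C)(C)C)[C@@H](O[Si](C)(C)C(C)(C)C)[C@@H](O[Si](C)(C)C(C)(C)C)[C@@]2(C)CC[C@@](O[Si](CC)(CC)CC)(C(C)C)[C@@H]12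
F10 | step 11 | cis-fused (5β-H) 6-ketone | O=C1C[C@](O)(CO[Si](C)(C)C(C)(C)C)[C@@H](O[Si](C)(C)C(C)(C)C)[C@@H](O[Si](C)(C)C(C)(C)C)[C@@]2(C)CC[C@@](O[Si](CC)(CC)CC)(C(C)C)[C@@H]12
F11 | step 11 | trans-fused (5α-H) 6-ketone | O=C1C[C@](O)(CO[Si](C)(C)C(C)(C)C)[C@@H](O[Si](C)(C)C(C)(C)C)[C@@H](O[Si](C)(C)C(C)(C)C)[C@@]2(C)CC[C@@](O[Si](CC)(CC)CC)(C(C)C)[C@H]12
F12 | step 9 | 8α,9α-epoxy-4β-(triethylsilyloxy)dauc-5-ene-10α,14-diol | C1[C@@]3(CO)O[C@H]3[C@@H](O)[C@@]2(C)CC[C@@](O[Si](CC)(CC)CC)(C(C)C)C2=C1
F13 | step 9 | 8α,9α-epoxy-14-iodo-4β-(triethylsilyloxy)dauc-5-en-10α-ol | C1[C@@]3(CI)O[C@H]3[C@@H](O)[C@@]2(C)CC[C@@](O[Si](CC)(CC)CC)(C(C)C)C2=C1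
F14 | step 9 | 4β-(triethylsilyloxy)dauca-5,8(14)-diene-9α,10α-diol | C1C(=C)[C@@H](O)[C@@H](O)[C@@]2(C)CC[C@@](O[Si](CC)(CC)CC)(C(C)C)C2=C1
F15 | step 9 | 8α,14-epoxy-4β-(triethylsilyloxy)dauc-5-ene-9α,10α-diol | C1[C@]3(CO3)[C@@H](O)[C@@H](O)[C@@]2(C)CC[C@@](O[Si](CC)(CC)CC)(C(C)C)C2=C1
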